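- In the product of the earlier teal run, left-handed product leads right-handed product 10 % to 2 % at 0.667 min, but 26 % to 9 % at 10.0 min. The excess sinks from 66.7 % to 48.6 %, as if the preference were weakening.

| flask | left-handed substrate | right-handed substrate | coupling partner | precatalyst | added ligand | remark | time |
|---|---|---|---|---|---|---|---|
| amber | 0.050 M | 0.050 M | 2.5 equiv | 1.3 mol% | 1.9 mM | the very flask that is asked about, followed so far |  |
| teal | 0.075 M | 0.075 M | 2.5 equiv | 1.3 mol% | 1.9 mM | run made earlier |  |
| flask | 0.050 M | 0.050 M | 2.50 equiv | 1.3 mol% | 1.9 mM |  | 10 min |

- amber (time / s: left-handed product / %, right-handed product / %): 10.0: 2, 2; 15.0: 3, 1; 25.0: 5, 2; 40.0: 7, 2; 60.0: 8, 4; 80.0: 13, 2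
- teal (time / min: left-handed product / %, right-handed product / %): 0.667: 10, 2; 2.00: 17, 4; 4.00: 22, 7; 5.00: 22, 10; 8.00: 26, 8; 10.0: 26, 9

(readings scatter by 1.5 percentage points)

- coupling partner is single-handed; left-handed substrate and right-handed substrate are mirror images of each other, charged as a racemate, each of them at the stated concentration
- the earlier runs were read with a standard deviation of 1.5 percentage points
- an excess is below zero if the other one leads
- the handed part of coupling partner does not stay in what it makes, so the products of the two hands are mirror images too

- left-handed product and right-handed product together, in percent of the left-handed substrate and right-handed substrate charged together, at 10 min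
- excess of left-handed product over right-handed product in the product at 10 min
- whether the exchange between left-handed substrate and right-handed substrate keeps pace with the reaction: how far the product's excess at 10 min gets from its value without exchange to its value with instant exchange (above 80 % keeps pace, below 20 % hardly takes part, else lags behind)

- One steady preference can give both numbers. Suppose each hand reacts first order in itself with the same coupling partner, without exchange. Then, however the coupling partner behaves in time, the logarithm of the fraction left of one hand bears a fixed ratio to that of the other: the selectivity factor.
- Over the last 4 teal readings, the products average 24.0 % and 8.50 %. Each hand is half the charge, so 52.0 % of the left-handed substrate and 83.0 % of the right-handed remain, and the factor reads 3.51. With a scatter of 1.5 percentage points on so small a product, this is a soft reading.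
- Less of the left-handed substrate remains than of the right-handed, so on this supposition the product ratio falls while the factor stands. You need compute only that correction. The starting excess is the factor less one over the factor plus one, 55.6 %, and the ratio shrinks by the share starting excess times conversion.
- The forecast says 29 %, excess 54 %, exchange hardly takes part: “The data only mildly favour no exchange.” It took a factor of 4. At its conversion, my factor gives a ratio of 2.94 and a lower excess, 49.3 %.

- The flask gives 31.6 % with excess 42.4 %, and exchange, going 1.4 % of the way, hardly takes part.

    2 coupling partner → self-condensation product (k = 3.71 L mol⁻¹ min⁻¹)
    coupling partner + right-handed substrate → right-handed product (k = 0.809 L mol⁻¹ min⁻¹)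
    racemization catalyst + added ligand ⇌ idle complex (K = 1100 L mol⁻¹, k = 4750 L mol⁻¹ min⁻¹)
    coupling partner + left-handed substrate → left-handed product (k = 2.40 L mol⁻¹ min⁻¹)
    coupling partner + precatalyst → racemization catalyst + spent reagent (k = 0.441 L mol⁻¹ min⁻¹)
    left-handed substrate + racemization catalyst ⇌ right-handed substrate + racemization catalyst, rate k6*[racemization catalyst]*[left-handed substrate] forward; the back reaction follows from the equilibrium constant (k = 171 L mol⁻¹ min⁻¹)

- Of its own charge, the flask keeps 56 % of the left-handed substrate and 81 % of the right-handed. The same logarithms on these answers give 2.98, below the teal reading. Its starting excess is 49.7 %. Carried to the neighbour with 10.0 equiv of coupling partner, at its 47.2 %, the correction gives a ratio of 2.28 and an excess of 39.0 %; that neighbour stands at 37.5 %.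

(The numbers in the tables were generated by integration for an exercise; noise was put on by code.)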